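The flask holds 0.010 M of electrophile, 3.00 equiv of nucleophile and 0.300 equiv of free base.

| flask | electrophile | nucleophile | free base | remark | time |
|---|---|---|---|---|---|
| dawn | 0.0067 M | 3 equiv | 0.30 equiv | run made earlier |  |
| summer | 0.015 M | 3 equiv | 0.30 equiv | run made earlier |  |
| midnight | 0.010 M | 4.5 equiv | 0.30 equiv | run made earlier |  |
| flask | 0.010 M | 3.00 equiv | 0.300 equiv |  | 3.0 h |

- dawn (time / h: electrophile / %, target / %): 0.417: 94.5, 5.5; 1.00: 86.8, 13.2; 2.00: 76.0, 22.9; 3.00: 68.0, 32.0
- summer (time / h: electrophile / %, target / %): 0.833: 77.8, 22.4; 1.50: 64.5, 35.1; 2.50: 51.2, 48.6; 3.00: 45.6, 53.5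
- midnight (time / h: electrophile / %, target / %): 0.417: 88.0, 12.3; 1.00: 73.2, 26.2; 2.00: 55.7, 44.4; 3.00: 43.3, 57.0

(standard deviation of a reading: 0.3 percentage points)

- the earlier runs do not show how much of nucleophile is bound; that part of a forecast is a guess

1. part of the electrophile that has reacted at 3.0 h
2. share of the unused nucleophile that is free and not bound as protonated nucleophile, at 3.0 h

If each target costs one nucleophile, the second-order constant of the summer run sags from 6.97 /M/h to 6.50 /M/h. So try a cost of two: one nucleophile reacts, and one is held as protonated nucleophile. Take rate = k[electrophile][nucleophile], with n equivalents charged, x the part reacted, and t the time: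

k = ln[(n − 2x)/(n(1 − x))] / ((n − 2)[electrophile]t), with [electrophile] as charged

The last readings give:

dawn 7.25 /M/h; summer 7.44 /M/h; midnight 7.29 /M/h

Their mean, 7.33 /M/h, is the doubled-cost constant. Turned round for the flask:

g = exp((n − 2)k[electrophile]t) = 1.25

x = n(g − 1)/(ng − 2) = 42.4 %

The weak link is the second nucleophile. The runs show it through rate and do not show bound nucleophile, so this part is a guess. Free base might take that acid first. But the first summer reading, with 22.2 % of the electrophile reacted, a smaller part than the 0.30 equiv of free base, already gives 7.27 /M/h. So my reckoning sets bound nucleophile equal to target: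

free share = (n − 2x)/(n − x) = 83.5 %

The forecast gives 42.5 % (41 % to 44 %) and, above my share, 86 % (81 % to 95 %), holding that “the nucleophile seems to take most of the acid”.

The flask gives 42.5 % reacted and 83.9 % free.

    electrophile → decomposition product (k = 6.25 × 10⁻⁸ /s)
    acid set free + free base ⇌ salt of the base, settled at all times (K = 1600 /M)
    2 free base → homo dimer (k = 0.0721 /M/s)
    electrophile + nucleophile → acid set free + target (k = 0.00203 /M/s)
    nucleophile + acid set free ⇌ protonated nucleophile, settled at all times (K = 25000 /M)
    acid set free → by-product carried off (k = 0.00158 /s)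

Read back from 42.5 %, the doubled-cost constant of the flask is 7.33 /M/h. At the start of the flask, equilibrium constant times charged concentration is 750 for nucleophile with acid set free, far above the 4.8 for free base. At 3.00 h the flask holds 0.00416 M of protonated nucleophile against 6.50 × 10⁻⁶ M of salt of the base. With 7.50 equiv of nucleophile, 7.33 /M/h gives 76.2 %, and that neighbour flask reached 76.2 %.

The readings are calculated for an exercise; noise was put on by code.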